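The ratio of feed time to run time is 0.188 in blue and 0.0521 in green, so the question concerns the early part of the run.

| flask | starting material | second substrate | free enzyme | remark | time |
|---|---|---|---|---|---|
| north | 16 mM | 14.4 mM | 3.2 µM | run made earlier |  |
| south | 11 mM | 14.4 mM | 3.2 µM | run made earlier |  |
| north-west | 24 mM | 14.4 mM | 3.2 µM | run made earlier |  |
| east | 16 mM | 14.4 mM | 6.4 µM | run made earlier |  |
| grey | 16 mM | 14.4 mM | 3.2 µM | everything together at the start | 8.0 h |
| blue | 16 mM (fed, over 1.5 h) | 14.4 mM | 3.2 µM | all else is in the flask from the start; the feed brings no volume worth counting | 8.0 h |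
| violet | 16 mM | 14.4 mM (fed, over 1.5 h) | 3.2 µM | all else is in the flask from the start; the feed brings no volume worth counting | 8.0 h |
| green | 16 mM (fed, over 25 min) | 14.4 mM | 3.2 µM | all else is in the flask from the start; the feed brings no volume worth counting | 8.0 h |

- north (time / h: side product / %, target / %): 0.417: 1.4, 1.6; 1.33: 0.4, 8.6; 2.50: 3.6, 15.4; 3.00: 6.3, 19.0; 5.00: 11.6, 27.2; 6.00: 13.8, 33.9; 8.00: 19.4, 46.7
- south (time / h: side product / %, target / %): 0.500: 0, 3.9; 1.33: 1.0, 10.4; 2.50: 3.3, 21.3; 4.00: 6.2, 31.6; 6.00: 13.3, 47.2; 8.00: 18.7, 58.5; 10.0: 20.6, 70.3
- north-west (time / h: side product / %, target / %): 0.833: 0, 3.0; 1.33: 0, 4.5; 2.00: 3.1, 7.6; 2.50: 3.9, 9.3; 4.00: 6.3, 14.7; 6.00: 11.9, 23.6; 10.0: 23.6, 36.6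
- east (time / h: side product / %, target / %): 0.833: 2.7, 9.4; 2.50: 7.9, 28.6; 4.00: 12.6, 42.4; 6.00: 16.9, 63.0; 10.0: 23.8, 77.7

(each reading ± 1 percentage point)

- which flask leads in amount of side product, in percent of the starting material charged ("all alike" within 1.5 percentage points) (grey / blue / violet / green / all alike)
- how much side product is there at the end, in percent of the starting material charged: grey
- how much side product is there at the end, in percent of the starting material charged: blue
- how much side product is there at the end, in percent of the starting material charged: violet
- how much side product is there at the end, in percent of the starting material charged: green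

- the numbers in the tables scatter with a standard deviation of 1 percentage point

The north run has grey's recipe and ends at 19.4% side product, so I put grey there. Counted against the north charge, target at 2.50 h is 15.4% in north, 14.6% in south and 14.0% in north-west. Turnover hardly follows the level, so I expect blue to rejoin grey once its feed ends.

Side product in north lags: 0.4% at 1.33 h, then 3.6% at 2.50 h. I take it as growing with the square of time, which gives grey 1.3 points by the end of the slow feed.

Now take two extremes. If the feed changed nothing, blue equals grey. If blue made no side product during its feed, it falls short by that 1.3 points. A steady feed holds on average half the charge, so I replace the rising level by its mean. Call the feed loss half of what the batch holds when the feed ends: 0.65 points for blue and 0.05 points for green. Even the full 1.3 points is smaller than the margin of 1.5 points. Violet is fed second substrate, not starting material, so this reckoning gives it no figure, and I leave it near grey. My call is all alike, with blue at 18.7%.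

The forecast names grey as leader, with grey 19.5%, blue 17.7%, violet 19.2% and green 19%, on the ground that “Side product rises with starting-material concentration”. My blue stands 1.0 point above its blue.

The simulation gives all alike: grey 19.5%, blue 18.9%, violet 19.2%, green 19.4%.

    starting material + free enzyme ⇌ first complex (K = 270 M⁻¹, k = 11300 M⁻¹ min⁻¹)
    first complex → loaded enzyme + first product (k = 28.9 min⁻¹)
    second substrate + loaded enzyme ⇌ second complex (K = 2600 M⁻¹, k = 2.22 × 10⁵ M⁻¹ min⁻¹)
    second complex → free enzyme + target (k = 6.46 min⁻¹)
    starting material + first product → side product (k = 0.298 M⁻¹ min⁻¹)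

Blue ends 0.60 points under grey, against a feed loss of 0.65 points. Now leave blue until 20 h. The feed loss of 0.65 points is a gap at 8.00 h, when blue holds 38% of its starting material and grey 36%. Grey at 80.0 h holds 28.9% side product and 0% starting material, and there you take nothing off. Blue at 20 h shows 28.9% side product and 71.1% target, with 0.017% left of the starting material, the limiting reagent here.

(The readings were computed for substances that don't exist; the scatter is artificial.)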